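**Retrosynthetic overview**
1. The target comes from hydrogenolysis of its tri-O-benzyl ether. In that ether the C7–O bond of the tetrahydrofuran is cut back to an open-chain tetraol. The ring closes when the C9' hydroxyl captures the C7 benzylic cation, which sets 7,8-trans.
2. The tetraol comes from LiAlH4 reduction of a trans-aldol (C7–C8 bond) between an (R)-β-benzyl-γ-butyrolactone and O-benzylvanillin.
3. The lactone comes from ozonolysis and lactonisation of a γ,δ-unsaturated ester. A Johnson–Claisen [3,3] shift makes that ester and forms the C8–C8' bond, with 1,3-chirality transfer from an (R,E)-allylic alcohol. The alcohol comes from cross-metathesis of a eugenol ether with (R)-but-3-en-2-ol.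
4. The eugenol ether carries the threo side chain and is built first. Its steps are Mitsunobu inversion (C8''–O–C4') of an α-hydroxy Weinreb amide from O-benzyl-L-serine, aryl Grignard addition, and Felkin–Anh ketone reduction (C7'').
5. Ring order: a temporary γ-butyrolactone forms in step 9 and is opened in step 11. The tetrahydrofuran, the only ring of the target that is made, closes in step 12.

Assumption: 1 and 11 are bought enantiopure. Lignan numbering is used: C7–C9 for the unit bearing the aryl group on the tetrahydrofuran, C7'–C9' for the benzyl unit, C7''–C9'' for the glycerol unit.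
Abbreviation: Ar* = 3-methoxy-4-{[(1R,2R)-3-(benzyloxy)-1-[4-(benzyloxy)-3-methoxyphenyl]-1-(pivaloyloxy)propan-2-yl]oxy}phenyl.

Step 1
Reactants: 1 O-benzyl-L-serine
Product: 2 (S)-3-(benzyloxy)-2-hydroxypropanoic acid
Conditions: NaNO2 (2 equiv), 1 M aq H2SO4, 0 °C to rt, 16 h
Reagents that add atoms: water (SMILES: O)
Why: Diazotisation of an α-amino acid with neighbouring carboxylate participation is a double inversion, so the serine centre is kept as the (S)-carbinol.

Step 2
Reactants: 2 (S)-3-(benzyloxy)-2-hydroxypropanoic acid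
Product: 3 (S)-3-(benzyloxy)-2-hydroxy-N-methoxy-N-methylpropanamide
Conditions: MeNH(OMe)·HCl (1.3 equiv), EDC·HCl (1.3 equiv), HOBt (10 mol %), N-methylmorpholine (2.6 equiv), CH2Cl2, 0 °C to rt
Reagents that add atoms: N,O-dimethylhydroxylamine hydrochloride (SMILES: CNOC.Cl)
Why: In this carbodiimide coupling (Weinreb amide formation) the amine outruns the free α-hydroxyl and the stereocentre is not touched.

Step 3
Reactants: 3 (S)-3-(benzyloxy)-2-hydroxy-N-methoxy-N-methylpropanamide; 4 eugenol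
Product: 5 (R)-2-(4-allyl-2-methoxyphenoxy)-3-(benzyloxy)-N-methoxy-N-methylpropanamide
Conditions: PPh3 (1.4 equiv), DIAD (1.4 equiv), toluene, 0 °C to rt
Reagents that add atoms: none
Why: In this Mitsunobu etherification the phenol displaces the carbonyl-activated oxyphosphonium group by SN2, which inverts (S) to (R) and sets C8'' together with the 8''-O-4' bond.

Step 4
Reactants: 5 (R)-2-(4-allyl-2-methoxyphenoxy)-3-(benzyloxy)-N-methoxy-N-methylpropanamide; 6 1-(benzyloxy)-4-bromo-2-methoxybenzene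
Product: 8 (R)-2-(4-allyl-2-methoxyphenoxy)-3-(benzyloxy)-1-[4-(benzyloxy)-3-methoxyphenyl]propan-1-one, via arylmagnesium bromide 7 (not isolated)
Conditions: 6 (1.4 equiv), Mg, THF, reflux; then 5, THF, 0 °C; poured into cold sat. aq NH4Cl
Reagents that add atoms: none
Why: In this Weinreb ketone synthesis the chelated tetrahedral adduct lasts until the buffered quench, so there is no over-addition and the α-aryloxy ketone never meets base.

Step 5
Reactants: 8 (R)-2-(4-allyl-2-methoxyphenoxy)-3-(benzyloxy)-1-[4-(benzyloxy)-3-methoxyphenyl]propan-1-one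
Product: 9 (1R,2R)-2-(4-allyl-2-methoxyphenoxy)-3-(benzyloxy)-1-[4-(benzyloxy)-3-methoxyphenyl]propan-1-ol (threo)
Conditions: L-Selectride (1.2 equiv), THF, −78 °C; then aq NaOH, H2O2, 0 °C
Reagents that add atoms: none
Why: In this polar Felkin–Anh reduction the bulky, non-chelating hydride attacks anti to the perpendicular C8''–OAr bond and past H, which gives (7''R), the threo isomer, under control of C8''.

Step 6
Reactants: 9 (1R,2R)-2-(4-allyl-2-methoxyphenoxy)-3-(benzyloxy)-1-[4-(benzyloxy)-3-methoxyphenyl]propan-1-ol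
Product: 10 (1R,2R)-2-(4-allyl-2-methoxyphenoxy)-3-(benzyloxy)-1-[4-(benzyloxy)-3-methoxyphenyl]propyl pivalate
Conditions: PivCl (2 equiv), Et3N (3 equiv), DMAP (20 mol %), CH2Cl2, rt to 40 °C
Reagents that add atoms: pivaloyl chloride (SMILES: CC(C)(C)C(=O)Cl)
Why: This DMAP-catalysed acylation with retention gives a non-enolisable ester that survives orthoester exchange, ozone and LDA and is removed at no extra cost in step 11.

Step 7
Reactants: 10 pivalate of 9; 11 (R)-but-3-en-2-ol
Product: 12 (1R,2R)-3-(benzyloxy)-1-[4-(benzyloxy)-3-methoxyphenyl]-2-{4-[(2E,4R)-4-hydroxypent-2-en-1-yl]-2-methoxyphenoxy}propyl pivalate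
Conditions: 11 (3 equiv), Hoveyda–Grubbs II (5 mol %), 1,4-benzoquinone (10 mol %), CH2Cl2, 40 °C
Reagents that add atoms: none
Why: Olefin cross-metathesis of a type I allylarene with a type II secondary allylic alcohol gives the E-alkene selectively, benzoquinone suppresses allyl-to-propenyl isomerisation, and the bought carbinol centre is not touched.

Step 8
Reactants: 12 (R,E)-allylic alcohol; 13 triethyl orthoacetate
Product: 15 ethyl (3R,4E)-3-(Ar*-methyl)hex-4-enoate, via mixed ketene acetal 14 (not isolated)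
Conditions: 13 (10 equiv, neat), EtCO2H (10 mol %), 138 °C, EtOH distilled off, 5 h
Reagents that add atoms: none
Why: In this Johnson–Claisen [3,3]-sigmatropic rearrangement the chair with equatorial methyl forms the C8–C8' bond suprafacially on the face that loses oxygen, so the (R,E)-carbinol is relayed into (R)-C8' and a new E-alkene.

Step 9
Reactants: 15 ethyl (3R,4E)-3-(Ar*-methyl)hex-4-enoate
Product: 17 (R)-4-(Ar*-methyl)dihydrofuran-2(3H)-one, via hydroxy ester 16 (not isolated)
Conditions: O3, CH2Cl2–MeOH 4:1, −78 °C (Sudan Red 7B end point); NaBH4, −78 to 0 °C; 1 M HCl, rt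
Reagents that add atoms: ozone (SMILES: [O-][O+]=O)
Why: In this ozonolysis with reductive work-up and spontaneous γ-lactonisation the alkene reacts far faster than the dialkoxyarenes, and the aldehyde is reduced cold so C8' is not epimerised.

Step 10
Reactants: 17 (R)-4-(Ar*-methyl)dihydrofuran-2(3H)-one; 18 4-(benzyloxy)-3-methoxybenzaldehyde
Product: 20 (3S,4R)-3-{[4-(benzyloxy)-3-methoxyphenyl](hydroxy)methyl}-4-(Ar*-methyl)dihydrofuran-2(3H)-one (both C7 epimers), via lithium enolate 19 (not isolated)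
Conditions: LDA (1.15 equiv), THF, −78 °C; 18 (1.2 equiv), −78 °C, 1 h; sat. aq NH4Cl at −78 °C
Reagents that add atoms: none
Why: In this lithium enolate aldol addition the aldehyde approaches anti to the β-benzyl group, so C8 is set trans to C8', and the C7 epimer mixture does not matter because C7 is reset in step 12.

Step 11
Reactants: 20 aldol lactone
Product: 21 (2R,3R)-2-{[4-(benzyloxy)-3-methoxyphenyl](hydroxy)methyl}-3-(4-{[(1R,2R)-3-(benzyloxy)-1-[4-(benzyloxy)-3-methoxyphenyl]-1-hydroxypropan-2-yl]oxy}-3-methoxybenzyl)butane-1,4-diol (both C7 epimers)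
Conditions: LiAlH4 (4 equiv), THF, 0 °C to rt; Fieser work-up
Reagents that add atoms: none
Why: This hydride reduction opens the lactone to the 1,4-diol and cleaves the pivalate in the same operation, and reduction beats retro-aldol so C8 is fixed.

Step 12
Reactants: 21 tetraol
Product: 22 4,4'',9''-tri-O-benzyl ether of the target (7S,8R,8'R,7''R,8''R)
Conditions: p-TsOH·H2O (5 mol %), CH2Cl2, 0 °C, 30 min
Reagents that add atoms: none
Why: In this acid-catalysed SN1 cycloetherification both C7 epimers give the same p-alkoxybenzyl cation, which the C9' hydroxyl captures to close the five-membered ring with aryl trans to the C8 hydroxymethyl group, while C7'' stays put because its cation is destabilised by the β-aryloxy group.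

Step 13
Reactants: 22 tri-O-benzyl ether
Product: 23 target CNP0158473.2
Conditions: H2 (1 atm), 10% Pd/C, EtOAc–EtOH 1:1, rt, stopped at 3 equiv H2
Reagents that add atoms: none
Why: In this catalytic hydrogenolysis under neutral conditions the unhindered O-benzyl groups cleave faster than the hindered secondary benzylic C–O bonds at C7 and C7'', and no stereocentre is affected.

**Compound list**
1 | O-benzyl-L-serine | N[C@@H](COCc1ccccc1)C(=O)O | starting material
2 | (S)-3-(benzyloxy)-2-hydroxypropanoic acid | O[C@@H](COCc1ccccc1)C(=O)O | intermediate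
3 | (S)-3-(benzyloxy)-2-hydroxy-N-methoxy-N-methylpropanamide | O[C@@H](COCc1ccccc1)C(=O)N(C)OC | intermediate
4 | eugenol (4-allyl-2-methoxyphenol) | C=CCc1ccc(O)c(OC)c1 | starting material
5 | (R)-2-(4-allyl-2-methoxyphenoxy)-3-(benzyloxy)-N-methoxy-N-methylpropanamide | C=CCc1ccc(O[C@H](COCc2ccccc2)C(=O)N(C)OC)c(OC)c1 | intermediate
6 | 1-(benzyloxy)-4-bromo-2-methoxybenzene | COc1cc(Br)ccc1OCc1ccccc1 | starting material
7 | [4-(benzyloxy)-3-methoxyphenyl]magnesium bromide | COc1cc([Mg]Br)ccc1OCc1ccccc1 | intermediate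
8 | (R)-2-(4-allyl-2-methoxyphenoxy)-3-(benzyloxy)-1-[4-(benzyloxy)-3-methoxyphenyl]propan-1-one | C=CCc1ccc(O[C@H](COCc2ccccc2)C(=O)c2ccc(OCc3ccccc3)c(OC)c2)c(OC)c1 | intermediate
9 | (1R,2R)-2-(4-allyl-2-methoxyphenoxy)-3-(benzyloxy)-1-[4-(benzyloxy)-3-methoxyphenyl]propan-1-ol | C=CCc1ccc(O[C@H](COCc2ccccc2)[C@H](O)c2ccc(OCc3ccccc3)c(OC)c2)c(OC)c1 | intermediate
10 | (1R,2R)-2-(4-allyl-2-methoxyphenoxy)-3-(benzyloxy)-1-[4-(benzyloxy)-3-methoxyphenyl]propyl pivalate | C=CCc1ccc(O[C@H](COCc2ccccc2)[C@H](OC(=O)C(C)(C)C)c2ccc(OCc3ccccc3)c(OC)c2)c(OC)c1 | intermediate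
11 | (R)-but-3-en-2-ol | C[C@@H](O)C=C | starting material
12 | (1R,2R)-3-(benzyloxy)-1-[4-(benzyloxy)-3-methoxyphenyl]-2-{4-[(2E,4R)-4-hydroxypent-2-en-1-yl]-2-methoxyphenoxy}propyl pivalate | C[C@@H](O)/C=C/Cc1ccc(O[C@H](COCc2ccccc2)[C@H](OC(=O)C(C)(C)C)c2ccc(OCc3ccccc3)c(OC)c2)c(OC)c1 | intermediate
13 | triethyl orthoacetate | CCOC(C)(OCC)OCC | starting material
14 | 1-ethoxyvinyl ether of 12 (mixed ketene acetal) | C=C(OCC)O[C@H](C)/C=C/Cc1ccc(O[C@H](COCc2ccccc2)[C@H](OC(=O)C(C)(C)C)c2ccc(OCc3ccccc3)c(OC)c2)c(OC)c1 | intermediate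
15 | ethyl (3R,4E)-3-(Ar*-methyl)hex-4-enoate | CCOC(=O)C[C@@H](Cc1ccc(O[C@H](COCc2ccccc2)[C@H](OC(=O)C(C)(C)C)c2ccc(OCc3ccccc3)c(OC)c2)c(OC)c1)/C=C/C | intermediate
16 | ethyl (R)-4-hydroxy-3-(Ar*-methyl)butanoate | CCOC(=O)C[C@@H](Cc1ccc(O[C@H](COCc2ccccc2)[C@H](OC(=O)C(C)(C)C)c2ccc(OCc3ccccc3)c(OC)c2)c(OC)c1)CO | intermediate
17 | (R)-4-(Ar*-methyl)dihydrofuran-2(3H)-one | O=C1C[C@@H](Cc2ccc(O[C@H](COCc3ccccc3)[C@H](OC(=O)C(C)(C)C)c3ccc(OCc4ccccc4)c(OC)c3)c(OC)c2)CO1 | intermediate
18 | 4-(benzyloxy)-3-methoxybenzaldehyde | COc1cc(C=O)ccc1OCc1ccccc1 | starting material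
19 | lithium enolate of 17 | [Li]OC1=C[C@@H](Cc2ccc(O[C@H](COCc3ccccc3)[C@H](OC(=O)C(C)(C)C)c3ccc(OCc4ccccc4)c(OC)c3)c(OC)c2)CO1 | intermediate
20 | (3S,4R)-3-{[4-(benzyloxy)-3-methoxyphenyl](hydroxy)methyl}-4-(Ar*-methyl)dihydrofuran-2(3H)-one, C7 epimers | O=C1[C@H](C(O)c2ccc(OCc3ccccc3)c(OC)c2)[C@@H](Cc2ccc(O[C@H](COCc3ccccc3)[C@H](OC(=O)C(C)(C)C)c3ccc(OCc4ccccc4)c(OC)c3)c(OC)c2)CO1 | intermediate
21 | (2R,3R)-tetraol (7-hydroxy-secoisolariciresinol type), C7 epimers | OC[C@H](C(O)c1ccc(OCc2ccccc2)c(OC)c1)[C@@H](Cc1ccc(O[C@H](COCc2ccccc2)[C@H](O)c2ccc(OCc3ccccc3)c(OC)c2)c(OC)c1)CO | intermediate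
22 | 4,4'',9''-tri-O-benzyl ether of the target | COc1cc([C@@H](O)[C@@H](COCc2ccccc2)Oc2ccc(C[C@H]3CO[C@H](c4ccc(OCc5ccccc5)c(OC)c4)[C@H]3CO)cc2OC)ccc1OCc1ccccc1 | intermediate
23 | CNP0158473.2, (7''R,8''R)-threo-guaiacylglycerol 8''-O-4' ether of (+)-lariciresinol | COc1cc([C@@H](O)[C@@H](CO)Oc2ccc(C[C@H]3CO[C@H](c4ccc(O)c(OC)c4)[C@H]3CO)cc2OC)ccc1O | target

Total step count: 13. Longest linear sequence: 13 steps (1 to 23).

**Three steps most likely to fail**

Step 5. The risks are the facial selectivity of the hydride and the configurational lability of ketone 8. The fallback sets out from 5 and comes back at 9.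
- DIBAL-H (THF, −78 °C) takes the Weinreb amide to the aldehyde (R)-2-(4-allyl-2-methoxyphenoxy)-3-(benzyloxy)propanal F1.
- This aldehyde is precomplexed with MgBr2·OEt2 in CH2Cl2 at −78 °C and treated with the Grignard reagent 7.
- In this Cram-chelate addition the aryl group is delivered instead of hydride. Chelation by the guaiacyl oxygens, which would erode step 5, now leads to the threo alcohol 9, and no enolisable aryl ketone is ever made.

Step 9. The risk is ozone attacking two electron-rich dialkoxyarenes and the benzyl ethers. The fallback sets out from 15 and comes back at 17.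
- Catalytic OsO4 with NMO (acetone–water) dihydroxylates only the alkene to ethyl (3R)-4,5-dihydroxy-3-(Ar*-methyl)hexanoate F2, as a mixture of carbinol epimers.
- NaIO4 (THF–water, pH 7) cleaves the glycol to ethyl (R)-3-formyl-4-(Ar*)butanoate F3.
- Immediate NaBH4 reduction at 0 °C gives 16, which lactonises to 17.

Step 12. The risks are ionisation at C7'' as well as at C7, and Friedel–Crafts closure to the aryltetralin. The fallback sets out from 20 and comes back at 22.
- LiBH4 (THF, 0 °C) reduces only the lactone and gives the 7''-O-pivaloyl derivative of tetraol 21 F4, so the side-chain benzylic oxygen stays acylated and much harder to ionise.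
- p-TsOH then closes the ring to the 7''-O-pivaloyl derivative of 22 F5.
- DIBAL-H (CH2Cl2, −78 °C) removes the pivalate to give 22.

**Further compounds**
F1 | step 5 | (R)-2-(4-allyl-2-methoxyphenoxy)-3-(benzyloxy)propanal | C=CCc1ccc(O[C@H](COCc2ccccc2)C=O)c(OC)c1
F2 | step 9 | ethyl (3R)-4,5-dihydroxy-3-(Ar*-methyl)hexanoate | CCOC(=O)C[C@@H](Cc1ccc(O[C@H](COCc2ccccc2)[C@H](OC(=O)C(C)(C)C)c2ccc(OCc3ccccc3)c(OC)c2)c(OC)c1)C(O)C(C)O
F3 | step 9 | ethyl (R)-3-formyl-4-(Ar*)butanoate | CCOC(=O)C[C@@H](Cc1ccc(O[C@H](COCc2ccccc2)[C@H](OC(=O)C(C)(C)C)c2ccc(OCc3ccccc3)c(OC)c2)c(OC)c1)C=O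
F4 | step 12 | 7''-O-pivaloyl derivative of tetraol 21 | OC[C@H](C(O)c1ccc(OCc2ccccc2)c(OC)c1)[C@@H](Cc1ccc(O[C@H](COCc2ccccc2)[C@H](OC(=O)C(C)(C)C)c2ccc(OCc3ccccc3)c(OC)c2)c(OC)c1)CO
F5 | step 12 | 7''-O-pivaloyl derivative of 22 | COc1cc([C@@H](OC(=O)C(C)(C)C)[C@@H](COCc2ccccc2)Oc2ccc(C[C@H]3CO[C@H](c4ccc(OCc5ccccc5)c(OC)c4)[C@H]3CO)cc2OC)ccc1OCc1ccccc1
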